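The cyclopentane C6–C7–C8–C9–C10 of the target, with C1 exocyclic on C10 between the methyl-bearing C6 and the isopropyl carbinol C9, is treated as a p-menthane six-membered ring (C6, C7, C8, C9, C1, C10) from which C1 has been extruded. Photochemical Wolff rearrangement of a 2-diazocyclohexanone (C1=O, C10=N2) shifts C9 from C1 to C10: one operation forms C9–C10, contracts the ring and leaves C1 as an ester. The precursor, made from (S)-carvone, already holds C6, C7 and C9 in their final configuration, with O9 as a triethylsilyl ether and O5/O7 as an acetonide. C1 and C5 are then extended and joined at C3=C4 by metathesis.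

Key step: step 11

Remark: C1–C10 are the atom labels of the target (C1 aroyloxy carbon, C2 CH2, C3=C4 alkene, C5 free carbinol, C6 quaternary methyl carbon, C7 acetoxy carbon, C8 CH2, C9 isopropyl carbinol, C10 ring-fusion CH); O5, O7, O9 are the oxygens on those carbons; β is the ring face that carries O7 (and the C9 isopropyl, later C5 on C6), α the opposite face (C6 methyl, O9).
Remark: the stereochemistry is relayed from (S)-carvone: its β isopropyl at C9 places O7 β (step 2), O7 delivers C5 to the β face of C6 (step 8), and O9 replaces H9 with overall retention (step 5); (R)-carvone would lead to the antipode.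
Remark: the C9 configuration of 5 is immaterial (C9 is planarised in step 5) and is drawn as retained.
Remark: numbers are given to the carvone-derived compounds and to the building blocks whose atoms reach the target; other reagents are named on the reagent lines.

Step 1
Reactants: 1 (S)-(+)-carvone
Product: 2 (S)-carvotanacetone [(5S)-2-methyl-5-(propan-2-yl)cyclohex-2-en-1-one]
Conditions: H2 (1 atm), RhCl(PPh3)3 (cat.), benzene, rt
Reagents that add atoms: none
Why: Homogeneous catalytic hydrogenation with RhCl(PPh3)3 should saturate only the unhindered 1,1-disubstituted isopropenyl alkene and leave the trisubstituted conjugated alkene and the C9 stereocentre untouched.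

Step 2
Reactants: 2 (S)-carvotanacetone
Product: 3 (1S,5S)-2-methyl-5-(propan-2-yl)cyclohex-2-en-1-ol (C7–OH β; cis to the C9 isopropyl)
Conditions: NaBH4, CeCl3·7H2O, MeOH, −78 → 0 °C
Reagents that add atoms: none
Why: Luche 1,2-reduction: hydride should add on the axial trajectory to the half-chair enone with the C9 isopropyl pseudoequatorial, which places the new C7–OH cis to the isopropyl group (β), the usual outcome for carvone-type enones.

Step 3
Reactants: 3 cis-allylic alcohol
Product: 4 (1S,5S)-2-methyl-5-(propan-2-yl)cyclohex-2-en-1-yl benzoate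
Conditions: PhCOCl, pyridine, DMAP (cat.), CH2Cl2, 0 °C → rt
Reagents that add atoms: benzoyl chloride, O=C(Cl)c1ccccc1
Why: DMAP-catalysed O-benzoylation of the secondary allylic alcohol with retention at C7; the benzoate has no α-hydrogen (needed in step 5) and deactivates C7–H in step 4.

Step 4
Reactants: 4 allylic benzoate
Product: 5 (1S,5S)-2-methyl-4-oxo-5-(propan-2-yl)cyclohex-2-en-1-yl benzoate (C1 ketone; C10=C6 alkene; C7–OBz β)
Conditions: CrO3, 3,5-dimethylpyrazole, CH2Cl2, −20 °C
Reagents that add atoms: chromium trioxide, O=[Cr](=O)=O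
Why: Allylic C–H oxidation by the CrO3–3,5-dimethylpyrazole complex: C7 is blocked by its deactivating ester and the methyl is a primary site, so the ring methylene C1 should be oxidised to the ketone, giving the transposed enone C1(=O)–C10=C6 without touching C7.

Step 5
Reactants: 5 enone benzoate
Product: 8 C9-triethylsilyloxy enone benzoate (O9 α; isopropyl β; O7 β), via triethylsilyl dienol ether 6 (not isolated), via silyloxy epoxide 7 (not isolated)
Conditions: LiN(iPr)2, Et3SiCl (in situ), THF, −78 → 0 °C; then mCPBA, hexane/CH2Cl2, −20 °C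
Reagents that add atoms: chlorotriethylsilane, CC[Si](Cl)(CC)CC; 3-chloroperbenzoic acid, OOC(=O)c1cccc(Cl)c1
Why: Rubottom oxidation: the amide base can enolise only towards C9 (C10 is sp2), the peracid should epoxidise the electron-rich silyl enol ether bond C9=C1 anti to the pseudoaxial C7 benzoate (as in additions to 5-substituted cyclohexa-1,3-dienes), and 1,4-silyl migration on opening of the epoxide delivers the C9 triethylsilyl ether with O9 α and the isopropyl β.

Step 6
Reactants: 8 C9-triethylsilyloxy enone benzoate
Product: 9 γ-hydroxy enone (C7–OH β; C9–OSiEt3 α)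
Conditions: K2CO3 (cat.), MeOH, 0 °C → rt
Reagents that add atoms: none
Why: Carbonate-catalysed transesterification (methanolysis) removes the benzoate with retention at C7; the enone has no α′-hydrogen left and the hindered tertiary triethylsilyl ether should survive.

Step 7
Reactants: 9 γ-hydroxy enone; 10 (bromomethyl)chlorodimethylsilane
Product: 11 C7 (bromomethyl)dimethylsilyl ether of 9
Conditions: BrCH2SiMe2Cl, Et3N, DMAP (cat.), CH2Cl2, 0 °C
Reagents that add atoms: (bromomethyl)chlorodimethylsilane (10), C[Si](C)(Cl)CBr
Why: O-Silylation of the only free hydroxyl by the chlorosilane installs the bromomethylsilyl tether on O7 without change at any stereocentre.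

Step 8
Reactants: 11 bromomethylsilyl ether
Product: 13 keto diol (C1 ketone; C5–OH on C6 β; C7–OH β; C6 methyl α; C9–OSiEt3 α), via cis-fused oxasilolane 12 (not isolated)
Conditions: Bu3SnH, AIBN (cat.), benzene, 80 °C (slow addition); then 30% H2O2, KF, KHCO3, THF/MeOH, rt
Reagents that add atoms: hydrogen peroxide, OO
Why: Silicon-tethered 5-exo-trig radical cyclisation (Nishiyama–Stork type): the nucleophilic α-silylmethyl radical adds to the enone β-carbon C6 and the five-membered oxasilolane can only be cis-fused, so C5 is delivered to the β face of C6 (methyl α), after which Tamao–Fleming oxidation turns C5–Si into C5–OH.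

Step 9
Reactants: 13 keto diol
Product: 14 O5,O7-isopropylidene acetal of 13 (acetonide ketone)
Conditions: 2-methoxypropene, pyridinium p-toluenesulfonate (cat.), CH2Cl2, 0 °C
Reagents that add atoms: 2-methoxypropene, COC(C)=C
Why: Acid-catalysed acetal formation: the cis-1,3-diol O5/O7 should close the six-membered isopropylidene acetal, and the enol ether reagent releases only one methanol so that the hindered C1 ketone is not ketalised.

Step 10
Reactants: 14 acetonide ketone
Product: 16 diazo ketone (C10=N2; C1=O; 6S,7S,9R; C9–OSiEt3 α; O5/O7 acetonide), via C10-trifluoroacetyl ketone 15 (not isolated)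
Conditions: LiN(SiMe3)2, THF, −78 °C; CF3CO2CH2CF3; then 4-AcNHC6H4SO2N3, Et3N, H2O (1 equiv), MeCN, rt
Reagents that add atoms: 2,2,2-trifluoroethyl trifluoroacetate (trifluoroacetyl group of 15), FC(F)(F)COC(=O)C(F)(F)F; 4-acetamidobenzenesulfonyl azide (N2 of 16), CC(=O)Nc1ccc(cc1)S(=O)(=O)N=[N+]=[N-]
Why: Detrifluoroacetylative Regitz-type diazo transfer: the lithium enolate can form only towards C10 because C9 carries no hydrogen, Claisen trifluoroacetylation activates C10, and the sulfonyl azide then transfers N2 with loss of the trifluoroacetyl group as the N-acylsulfonamide.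

Step 11
Reactants: 16 diazo ketone
Product: 19 methyl cyclopentanecarboxylate (6S,7S,9R,10R; CO2Me α; C9–OSiEt3 α; O5/O7 acetonide), via ketene 17 (not isolated), via C10-epimeric methyl ester 18 (not isolated)
Conditions: hν (365 nm), MeOH, 0 °C; then NaOMe (cat.), MeOH, rt
Reagents that add atoms: methanol, CO
Why: Light expels N2 from the cyclic, s-cis-locked diazo ketone and the bond C1–C9 migrates to the electron-deficient C10 (Wolff rearrangement), giving ketene 17, which methanol traps as the ester. The closest known reaction type is the photochemical Wolff ring contraction of 2-diazocycloalkanones in an alcohol. The cyclopentane C6–C7–C8–C9–C10 is closed by a 1,2-shift of the ring carbon C9 from C1 to C10 (ring contraction with extrusion of C1), not by cyclisation of a chain. C9 migrates with retention, so O9 stays α and the isopropyl β, while C6 and C7 are spectators. The new centre C10 is first set by unselective protonation of the ester enol (18 and 19) and then equilibrated by catalytic NaOMe to 19, in which the ester lies on the α face, trans to the isopropyl group and to C5 of the cis-fused dioxane. The step needs regioselective migration, which the ring guarantees, and a clean equilibration, for which 16 carries a tertiary triethylsilyl ether (stable to methoxide, poor leaving group) and no second enolisable position.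

Step 12
Reactants: 19 methyl ester
Product: 21 diol (C1–OH primary; C9–OH tertiary; O5/O7 acetonide), via silyl ether alcohol 20 (not isolated)
Conditions: LiAlH4, THF, 0 °C → rt; then Bu4NF, THF, rt
Reagents that add atoms: none
Why: Hydride reduction of the ester to the primary alcohol followed by fluoride cleavage of the Si–O bond; neither operation touches a stereocentre and the acetonide is inert to both reagents.

Step 13
Reactants: 21 diol
Product: 22 β-hydroxy aldehyde (C1 aldehyde α on C10; C9–OH free)
Conditions: Dess–Martin periodinane, pyridine, CH2Cl2, 0 °C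
Reagents that add atoms: none
Why: Dess–Martin oxidation converts the primary alcohol into the aldehyde under non-basic conditions, the tertiary C9–OH being unoxidisable, and C10 stays α because that is also its thermodynamic orientation.

Step 14
Reactants: 22 β-hydroxy aldehyde; 23 methallylmagnesium chloride
Product: 24 (1S)-carbinol carrying the methallyl group (C2, C3 and the C3 methyl) on C1, C9–OH free
Conditions: CH2=C(CH3)CH2MgCl (3 equiv), THF, −78 °C
Reagents that add atoms: methallylmagnesium chloride (23), CC(=C)C[Mg]Cl
Why: Grignard addition under Cram-chelate control: the first equivalent forms the C9 magnesium alkoxide, which binds the aldehyde oxygen in a six-membered chelate cis-fused to the cyclopentane, so the methallyl group should add to C1 on the side of C10–H and anti to C6, which gives the (1S)-carbinol.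

Step 15
Reactants: 24 (1S)-carbinol; 25 4-methoxybenzoyl chloride
Product: 26 C1 4-methoxybenzoate of 24
Conditions: 4-MeOC6H4COCl, Et3N, DMAP, CH2Cl2, rt → 40 °C
Reagents that add atoms: 4-methoxybenzoyl chloride (25), COc1ccc(cc1)C(Cl)=O
Why: DMAP-catalysed acylation (nucleophilic catalysis) should esterify only the secondary C1–OH, the tertiary C9–OH being too hindered to react.

Step 16
Reactants: 26 acetonide 4-methoxybenzoate
Product: 27 triol (C5–OH, C7–OH, C9–OH) C1 4-methoxybenzoate
Conditions: pyridinium p-toluenesulfonate (cat.), MeOH, 40 °C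
Reagents that add atoms: none
Why: Acid-catalysed transacetalisation to methanol releases the O5/O7 diol under conditions that should leave the aryl ester, the 1,1-disubstituted alkene and the tertiary alcohol untouched.

Step 17
Reactants: 27 triol
Product: 28 C5 aldehyde (on quaternary C6; C7–OH and C9–OH free)
Conditions: TEMPO (cat.), PhI(OAc)2, CH2Cl2, rt
Reagents that add atoms: none
Why: Oxoammonium (TEMPO) oxidation is selective for the primary C5–OH over the secondary C7–OH and the tertiary C9–OH, and the resulting aldehyde on quaternary C6 can neither enolise nor eliminate.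

Step 18
Reactants: 28 hydroxy aldehyde; 29 acetic anhydride
Product: 30 C7 acetate of 28
Conditions: Ac2O, pyridine, DMAP (cat.), CH2Cl2, 0 °C → rt
Reagents that add atoms: acetic anhydride (29), CC(=O)OC(C)=O
Why: DMAP-catalysed acetylation of the only secondary alcohol (O7) with retention; the tertiary C9–OH should stay free and the aldehyde has no α-hydrogen.

Step 19
Reactants: 30 acetoxy aldehyde; 31 vinyl bromide
Product: 32 (5S)-vinyl carbinol (diene: vinyl on C5, methallyl on C1)
Conditions: CH2=CHBr, CrCl2, NiCl2 (cat.), DMF, rt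
Reagents that add atoms: vinyl bromide (31), C=CBr
Why: Nozaki–Hiyama–Kishi vinylation tolerates both esters and the free tertiary alcohol, and by the Felkin–Anh model the vinylchromium reagent should add to C5 anti to the larger ring carbon C10 and past the C6 methyl with the carbonyl oxygen beside C7, which gives the (5S)-carbinol (O5 α, cis to the C6 methyl).

Step 20
Reactants: 32 diene
Product: 33 CNP0261832.1 (target)
Conditions: second-generation Grubbs catalyst (cat.), CH2Cl2, 40 °C
Reagents that add atoms: none
Why: Ring-closing metathesis between the vinyl group (C4) and the 1,1-disubstituted alkene (C3) closes the seven-membered ring as the trisubstituted C3=C4 alkene with loss of ethene; the trans-disposed chains on C6 and C10 give the trans-fused bicycle and no stereocentre is touched.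

Compound list
1 | (S)-(+)-carvone | CC1=CC[C@@H](CC1=O)C(C)=C | starting material
2 | (S)-carvotanacetone | CC1=CC[C@@H](CC1=O)C(C)C | intermediate
3 | (1S,5S)-2-methyl-5-(propan-2-yl)cyclohex-2-en-1-ol | CC1=CC[C@@H](C[C@@H]1O)C(C)C | intermediate
4 | (1S,5S)-2-methyl-5-(propan-2-yl)cyclohex-2-en-1-yl benzoate | CC1=CC[C@@H](C[C@@H]1OC(=O)c2ccccc2)C(C)C | intermediate
5 | (1S,5S)-2-methyl-4-oxo-5-(propan-2-yl)cyclohex-2-en-1-yl benzoate | CC1=CC(=O)[C@@H](C[C@@H]1OC(=O)c2ccccc2)C(C)C | intermediate
6 | triethylsilyl dienol ether of 5 (C9=C1(OSiEt3)–C10=C6) | CC1=CC(O[Si](CC)(CC)CC)=C(C(C)C)C[C@@H]1OC(=O)c2ccccc2 | intermediate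
7 | C9–C1 α-epoxide of 6 (silyloxy epoxide) | CC1=C[C@@]2(O[Si](CC)(CC)CC)O[C@@]2(C(C)C)C[C@@H]1OC(=O)c3ccccc3 | intermediate
8 | enone with C9–OSiEt3 α, isopropyl β, C7–OBz β | CC1=CC(=O)[C@](O[Si](CC)(CC)CC)(C(C)C)C[C@@H]1OC(=O)c2ccccc2 | intermediate
9 | γ-hydroxy enone (C7–OH β, C9–OSiEt3 α) | CC1=CC(=O)[C@](O[Si](CC)(CC)CC)(C(C)C)C[C@@H]1O | intermediate
10 | (bromomethyl)chlorodimethylsilane | C[Si](C)(Cl)CBr | starting material
11 | C7 (bromomethyl)dimethylsilyl ether of 9 | CC1=CC(=O)[C@](O[Si](CC)(CC)CC)(C(C)C)C[C@@H]1O[Si](C)(C)CBr | intermediate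
12 | cis-fused oxasilolane ketone (O7–SiMe2–C5 ring across C7–C6) | O=C1C[C@@]2(C)C[Si](C)(C)O[C@H]2C[C@@]1(O[Si](CC)(CC)CC)C(C)C | intermediate
13 | keto diol (C5–OH, C7–OH β; C6 methyl α; C9–OSiEt3 α) | O=C1C[C@@](C)(CO)[C@@H](O)C[C@@]1(O[Si](CC)(CC)CC)C(C)C | intermediate
14 | O5,O7-acetonide ketone | O=C1C[C@@]2(C)COC(C)(C)O[C@H]2C[C@@]1(O[Si](CC)(CC)CC)C(C)C | intermediate
15 | C10-trifluoroacetyl ketone (C10 enolised, unassigned) | O=C1C(C(=O)C(F)(F)F)[C@@]2(C)COC(C)(C)O[C@H]2C[C@@]1(O[Si](CC)(CC)CC)C(C)C | intermediate
16 | (6S,7S,9R)-2-diazo ketone (C10=N2, C1=O) | O=C1C(=[N+]=[N-])[C@@]2(C)COC(C)(C)O[C@H]2C[C@@]1(O[Si](CC)(CC)CC)C(C)C | intermediate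
17 | cyclopentylidene ketene (C10=C1=O) | O=C=C1[C@@]2(C)COC(C)(C)O[C@H]2C[C@@]1(O[Si](CC)(CC)CC)C(C)C | intermediate
18 | C10-epimeric methyl ester (CO2Me β) | COC(=O)[C@H]1[C@@]2(C)COC(C)(C)O[C@H]2C[C@@]1(O[Si](CC)(CC)CC)C(C)C | intermediate
19 | (6S,7S,9R,10R)-methyl cyclopentanecarboxylate (CO2Me α) | COC(=O)[C@@H]1[C@@]2(C)COC(C)(C)O[C@H]2C[C@@]1(O[Si](CC)(CC)CC)C(C)C | intermediate
20 | C1 primary alcohol, C9–OSiEt3 | OC[C@@H]1[C@@]2(C)COC(C)(C)O[C@H]2C[C@@]1(O[Si](CC)(CC)CC)C(C)C | intermediate
21 | C1,C9-diol | OC[C@@H]1[C@@]2(C)COC(C)(C)O[C@H]2C[C@@]1(O)C(C)C | intermediate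
22 | C1 aldehyde with free C9–OH | O=C[C@@H]1[C@@]2(C)COC(C)(C)O[C@H]2C[C@@]1(O)C(C)C | intermediate
23 | methallylmagnesium chloride | CC(=C)C[Mg]Cl | starting material
24 | (1S)-methallyl carbinol | CC(=C)C[C@H](O)[C@@H]1[C@@]2(C)COC(C)(C)O[C@H]2C[C@@]1(O)C(C)C | intermediate
25 | 4-methoxybenzoyl chloride | COc1ccc(cc1)C(Cl)=O | starting material
26 | C1 4-methoxybenzoate, O5/O7 acetonide | CC(=C)C[C@H](OC(=O)c3ccc(OC)cc3)[C@@H]1[C@@]2(C)COC(C)(C)O[C@H]2C[C@@]1(O)C(C)C | intermediate
27 | triol C1 4-methoxybenzoate | CC(=C)C[C@H](OC(=O)c2ccc(OC)cc2)[C@@H]1[C@@](C)(CO)[C@@H](O)C[C@@]1(O)C(C)C | intermediate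
28 | C5 aldehyde, C7–OH free | CC(=C)C[C@H](OC(=O)c2ccc(OC)cc2)[C@@H]1[C@@](C)(C=O)[C@@H](O)C[C@@]1(O)C(C)C | intermediate
29 | acetic anhydride | CC(=O)OC(C)=O | starting material
30 | C5 aldehyde C7 acetate | CC(=C)C[C@H](OC(=O)c2ccc(OC)cc2)[C@@H]1[C@@](C)(C=O)[C@@H](OC(C)=O)C[C@@]1(O)C(C)C | intermediate
31 | vinyl bromide | C=CBr | starting material
32 | (5S)-vinyl carbinol diene | CC(=C)C[C@H](OC(=O)c2ccc(OC)cc2)[C@@H]1[C@@](C)([C@@H](O)C=C)[C@@H](OC(C)=O)C[C@@]1(O)C(C)C | intermediate
33 | CNP0261832.1 (C1 S, C5 S, C6 S, C7 S, C9 R, C10 S) | COc1ccc(C(=O)O[C@H]2CC(C)=C[C@H](O)[C@@]3(C)[C@@H](OC(C)=O)C[C@@](O)(C(C)C)[C@H]23)cc1 | target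

Total step count: 20. Longest linear sequence: 20 steps from (S)-carvone; all other inputs are commercial reagents.

Steps most likely to fail

Step 11. The risk is that the base equilibration at C10 is accompanied by β-elimination of the C9 silyloxy group, or that it stops at an unfavourable epimer ratio. The fallback sets out from 16 and returns at 20. Irradiation of 16 in THF containing ethanethiol should trap the ketene as the S-ethyl thioesters, a C10 mixture containing the β-epimer F1. The much more acidic thioester α-hydrogen allows equilibration with DBU in CH2Cl2, aprotic and without alkoxide, to the α-thioester F2. LiAlH4 reduction of F2 gives alcohol 20, and Bu4NF then gives 21.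

Step 14. The risk is retro-aldol fragmentation of the magnesium β-alkoxide, or poor facial selectivity because the allylic Grignard reagent reacts faster than the chelate can direct it. The fallback sets out from 20 and returns at 27. Alcohol 20 is isolated without fluoride treatment and oxidised with Dess–Martin periodinane to the silyloxy aldehyde F3. Reagent-controlled asymmetric methallylboration follows, with the B-methallyldiisopinocampheylborane made from (−)-Ipc2BOMe and 23 at −78 °C, the antipode that adds to the Si face of aldehydes. It should give the (1S)-carbinol F4. Acylation with 25 after deprotonation with LiN(SiMe3)2 gives the 4-methoxybenzoate F5. HCl (cat.) in MeOH then removes the triethylsilyl ether and the acetonide together to reach 27.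

Step 19. The risk is poor facial selectivity of the vinylchromium addition to the α-quaternary aldehyde. The fallback sets out from 30 and returns at 33. The adduct is carried on as the mixture of 32 and its C5 epimer F6. Metathesis as in step 20 gives 33 together with its C5 epimer F7. MnO2 in CH2Cl2 oxidises the allylic alcohols of this mixture to the single enone F8 (C5=O conjugated with C3=C4). Luche reduction (NaBH4, CeCl3·7H2O, MeOH, −78 °C) should then add hydride anti to the angular C6 methyl and return 33.

Further compounds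
F1 | step 11 | S-ethyl thioester, C10 epimer with the thioester β | CCSC(=O)[C@H]1[C@@]2(C)COC(C)(C)O[C@H]2C[C@@]1(O[Si](CC)(CC)CC)C(C)C
F2 | step 11 | S-ethyl thioester with the thioester α | CCSC(=O)[C@@H]1[C@@]2(C)COC(C)(C)O[C@H]2C[C@@]1(O[Si](CC)(CC)CC)C(C)C
F3 | step 14 | C1 aldehyde with C9–OSiEt3 | O=C[C@@H]1[C@@]2(C)COC(C)(C)O[C@H]2C[C@@]1(O[Si](CC)(CC)CC)C(C)C
F4 | step 14 | (1S)-methallyl carbinol with C9–OSiEt3 | CC(=C)C[C@H](O)[C@@H]1[C@@]2(C)COC(C)(C)O[C@H]2C[C@@]1(O[Si](CC)(CC)CC)C(C)C
F5 | step 14 | C1 4-methoxybenzoate with C9–OSiEt3 | CC(=C)C[C@H](OC(=O)c3ccc(OC)cc3)[C@@H]1[C@@]2(C)COC(C)(C)O[C@H]2C[C@@]1(O[Si](CC)(CC)CC)C(C)C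
F6 | step 19 | C5 epimer of 32 | CC(=C)C[C@H](OC(=O)c2ccc(OC)cc2)[C@@H]1[C@@](C)([C@H](O)C=C)[C@@H](OC(C)=O)C[C@@]1(O)C(C)C
F7 | step 19 | C5 epimer of 33 | COc1ccc(C(=O)O[C@H]2CC(C)=C[C@@H](O)[C@@]3(C)[C@@H](OC(C)=O)C[C@@](O)(C(C)C)[C@H]23)cc1
F8 | step 19 | C5 enone | COc1ccc(C(=O)O[C@H]2CC(C)=CC(=O)[C@@]3(C)[C@@H](OC(C)=O)C[C@@](O)(C(C)C)[C@H]23)cc1
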